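The decalin is disconnected across its ring-fusion bond C5–C10 (labdane numbering), which belongs to both ring A and ring B, together with C8–C9. Both bonds are made in one catalyst-controlled intramolecular Diels–Alder reaction of an acyclic (2E,8Z,10E)-trienal: the C9=C10 enal (C11 = CHO) is tethered through C1–C4, carrying the C4 gem-dimethyl group, to the 2-silyloxy diene C5=C6(OTBS)–C7=C8. One operation closes rings A and B, creates the quaternary C10 and sets C5, C9 and C10 with the trans fusion. The C6 enol ether then delivers the 6α- and 8α-oxygens, the C11 aldehyde the side chain, whose C13 carbinol comes from a Sharpless epoxidation.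

Key step: step 8

Remark: atoms carry labdane numbers throughout (decalin C1–C10, side chain C11–C16, C17 on C8, C18 and C19 on C4, C20 on C10); α is the face of H-5, β the face of C20.

Step 1
Reactants: 1 mesityl oxide
Product: 2 4,4-dimethylhept-6-en-2-one
Conditions: allyltrimethylsilane, TiCl4, CH2Cl2, −78 °C; H2O
Reagents that add atoms: allyltrimethylsilane, C=CC[Si](C)(C)C
Why: Hosomi–Sakurai conjugate allylation, in which the TiCl4-activated enone is attacked at its β,β-disubstituted carbon by the γ-carbon of the allylsilane, so that the quaternary C4 with both methyl groups and C1–C3 are in place in one step and no stereocentre is formed.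

Step 2
Reactants: 2 4,4-dimethylhept-6-en-2-one
Product: 5 (2E)-6,6-dimethylnona-2,8-dien-4-one, via aldol adduct 3 (not isolated), via mesylate 4 (not isolated)
Conditions: LiN(iPr)2, THF, −78 °C; CH3CHO; MsCl, −78 → 0 °C; then DBU, 23 °C
Reagents that add atoms: acetaldehyde, CC=O
Why: Directed aldol condensation, in which kinetic deprotonation occurs at the unhindered methyl group and not at the neopentyl CH2, and in situ mesylation with E1cB elimination gives the thermodynamically favoured (E)-enone with no stereocentre left.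

Step 3
Reactants: 5 (2E)-6,6-dimethylnona-2,8-dien-4-one
Product: 6 tert-butyl{[(2E,4Z)-6,6-dimethylnona-2,4,8-trien-4-yl]oxy}dimethylsilane
Conditions: TBSOTf, Et3N, CH2Cl2, 0 °C
Reagents that add atoms: tert-butyldimethylsilyl triflate, CC(C)(C)[Si](C)(C)OS(=O)(=O)C(F)(F)F
Why: Soft enolisation (silyl triflate and amine) of the (E)-alkenyl ketone should take place at the α′-CH2 (C5) and not at the γ-methyl group, and gives the cross-conjugated 2-silyloxydiene as the more stable (Z)-enol ether, with oxygen cis to the tert-alkyl group so that the tether sits on the outside position of the diene.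

Step 4
Reactants: 7 methyl acetoacetate
Product: 8 methyl (2E)-3-{[(trifluoromethyl)sulfonyl]oxy}but-2-enoate
Conditions: Tf2O, aq Me4NOH, hexane, 5 °C
Reagents that add atoms: triflic anhydride, O=S(=O)(OS(=O)(=O)C(F)(F)F)C(F)(F)F
Why: O-Triflation of the non-chelated tetramethylammonium enolate of the β-keto ester should give the (E)-enol triflate, with the triflate trans to the ester, which is the geometry that later places C20 cis to C11.

Step 5
Reactants: 8 methyl (2E)-3-{[(trifluoromethyl)sulfonyl]oxy}but-2-enoate
Product: 9 (2E)-4-hydroxybut-2-en-2-yl trifluoromethanesulfonate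
Conditions: iBu2AlH, CH2Cl2, −78 °C; aq potassium sodium tartrate
Reagents that add atoms: none
Why: Hydride reduction of the ester to the allylic alcohol at low temperature leaves the vinyl triflate and the alkene geometry untouched.

Step 6
Reactants: 6 tert-butyl{[(2E,4Z)-6,6-dimethylnona-2,4,8-trien-4-yl]oxy}dimethylsilane; 9 (2E)-4-hydroxybut-2-en-2-yl trifluoromethanesulfonate
Product: 11 (2E,8Z,10E)-9-[(tert-butyldimethylsilyl)oxy]-3,7,7-trimethyldodeca-2,8,10-trien-1-ol, via alkylborane 10 (not isolated)
Conditions: 9-borabicyclo[3.3.1]nonane (9-BBN-H), THF, 0 → 23 °C; then 9, PdCl2(dppf) (5 mol %; dppf = 1,1′-bis(diphenylphosphino)ferrocene), AsPh3, Cs2CO3, DMF/H2O, 23 °C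
Reagents that add atoms: none
Why: Anti-Markovnikov hydroboration selects the monosubstituted alkene over the hindered conjugated silyloxydiene, and the B-alkyl Suzuki–Miyaura coupling with the vinyl triflate proceeds with retention, which fixes the (2E)-trisubstituted alkene with the tether trans to C11.

Step 7
Reactants: 11 (2E,8Z,10E)-9-[(tert-butyldimethylsilyl)oxy]-3,7,7-trimethyldodeca-2,8,10-trien-1-ol
Product: 12 (2E,8Z,10E)-9-[(tert-butyldimethylsilyl)oxy]-3,7,7-trimethyldodeca-2,8,10-trienal
Conditions: activated MnO2, CH2Cl2, 23 °C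
Reagents that add atoms: none
Why: Allylic alcohol oxidation with MnO2 is neutral, should keep the (2E) geometry and is tolerated by the silyl dienol ether.

Step 8
Reactants: 12 (2E,8Z,10E)-9-[(tert-butyldimethylsilyl)oxy]-3,7,7-trimethyldodeca-2,8,10-trienal
Product: 13 6-[(tert-butyldimethylsilyl)oxy]-12,13,14,15,16-pentanorlabd-6-en-11-al (trans-fused; H-5α, H-8α with C17 β, H-9α with CHO β, C20 β)
Conditions: (R)-3,3-diphenyl-1-(2-methylphenyl)tetrahydro-1H,3H-pyrrolo[1,2-c][1,3,2]oxazaborole (20 mol %), HNTf2 (18 mol %), CH2Cl2, −78 → −40 °C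
Reagents that add atoms: none
Why: Complexation of the formyl oxygen of 12 by the protonated oxazaborolidine lowers the LUMO of the C9=C10 enal, and the tethered 2-silyloxydiene adds in a concerted but strongly asynchronous [4+2] in which C5, the nucleophilic diene terminus, bonds to the β-carbon C10 ahead of C8–C9. The closest known reaction type is the Lewis-acid-catalysed (oxazaborolidinium-catalysed, enantioselective) type 1 intramolecular Diels–Alder reaction of 2,8,10-trienals to trans-fused octalins, joined to the established use of 2-silyloxydienes with this catalyst class. Ring A (C1–C5, C10) closes through the four-carbon tether as a chair in the anti, trans-fusing mode by forming the fusion bond C5–C10, and ring B (C5–C10) is the new cyclohexene, closed suprafacially by C5–C10 and C8–C9 in the endo mode. C9 and C10 are fixed relative to each other by the (2E)-enal (C11 and C20 cis), C5 by the endo transition state with the tether exo and C4 on the outside position of the (8Z)-enol ether (H-5 trans to C20), C8 by the (10E)-propenyl terminus (C17 cis to C11, a centre erased in step 10), and the absolute sense by the catalyst, for which the (R)-oxazaborolidine is proposed to leave open to C5 the Re face of C10 (C9 → C1 → C20 clockwise), the (S)-catalyst being the choice if the first adduct shows the opposite sense. The step needs endo over exo closure, one enal face and C5–C10 bonding in preference to 1,2-addition at the formyl group. These are secured by the endo preference of the catalyst-bound formyl group, the chiral pocket, the matched polarity of the diene (silyloxy at C6 para and methyl at C8 ortho to the formyl-bearing C9), the Thorpe–Ingold effect of the C4 gem-dimethyl group and the eight-membered ring that 1,2-addition would need.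

Step 9
Reactants: 13 6-[(tert-butyldimethylsilyl)oxy]-12,13,14,15,16-pentanorlabd-6-en-11-al
Product: 14 tert-butyldimethylsilyl enol ether of 13,14,15,16-tetranorlabda-6,11-dien-6-ol
Conditions: Ph3PCH3Br, KOtBu, THF, 0 °C; then 13, −78 → 0 °C
Reagents that add atoms: methyltriphenylphosphonium bromide, C[P+](c1ccccc1)(c1ccccc1)c1ccccc1.[Br-]
Why: Wittig methylenation of the aldehyde adds C12, the silyl enol ether is inert to the ylide, and the equatorial 9β-substituent is the stable configuration at the α-carbon, so C9 is not at risk.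

Step 10
Reactants: 14 tert-butyldimethylsilyl enol ether of 13,14,15,16-tetranorlabda-6,11-dien-6-ol
Product: 15 13,14,15,16-tetranorlabda-7,11-dien-6-one
Conditions: Pd(OAc)2 (1.1 equiv), MeCN, 23 °C
Reagents that add atoms: none
Why: Saegusa–Ito oxidation, in which palladation of the silyl enol ether at C7 from the open α-face and syn β-hydride elimination of H-8α give the 7-en-6-one, the only β-hydrogen being on C8 so that the regiochemistry is fixed.

Step 11
Reactants: 15 13,14,15,16-tetranorlabda-7,11-dien-6-one
Product: 16 7α,8α-epoxy-13,14,15,16-tetranorlabd-11-en-6-one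
Conditions: 30% aq H2O2, NaOH, MeOH, 0 → 23 °C
Reagents that add atoms: hydrogen peroxide, OO
Why: Weitz–Scheffer nucleophilic epoxidation, in which hydroperoxide should add to C8 from the α-face because the β-face is blocked by the syn-axial C20 methyl group, and ring closure of the enolate gives the 7α,8α-epoxide and so sets C8 (oxygen α, C17 β).

Step 12
Reactants: 16 7α,8α-epoxy-13,14,15,16-tetranorlabd-11-en-6-one
Product: 18 13,14,15,16-tetranorlabd-11-ene-6α,8α-diol, via hydroxy ketone 17 (not isolated)
Conditions: Li, NH3 (l), THF, EtOH, −78 → −33 °C; NH4Cl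
Reagents that add atoms: none
Why: Dissolving-metal reduction first cleaves the C7–O bond α to the ketone to give the β-hydroxy ketone with C8 untouched and then reduces the ketone under thermodynamic control to the equatorial 6α-alcohol, since the 6β-epimer would face the two syn-axial methyl groups C19 and C20, while the isolated vinyl group is not reduced.

Step 13
Reactants: 18 13,14,15,16-tetranorlabd-11-ene-6α,8α-diol; 9 (2E)-4-hydroxybut-2-en-2-yl trifluoromethanesulfonate
Product: 20 (13E)-labd-13-ene-6α,8α,15-triol, via alkylborane 19 (not isolated)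
Conditions: 9-BBN-H (3.5 equiv), THF, 23 → 50 °C; then 9, PdCl2(dppf) (5 mol %), AsPh3, Cs2CO3, DMF/H2O, 23 °C
Reagents that add atoms: none
Why: Hydroboration of the vinyl group (the hydroxyl groups are tolerated with excess borane) followed by B-alkyl Suzuki–Miyaura coupling with the same (E)-vinyl triflate gives the (13E)-allylic alcohol with retention of the alkene geometry.

Step 14
Reactants: 20 (13E)-labd-13-ene-6α,8α,15-triol
Product: 21 (13R,14R)-13,14-epoxylabdane-6α,8α,15-triol
Conditions: Ti(OiPr)4 (1.2 equiv), D-(−)-diethyl tartrate (1.5 equiv), tBuOOH, 4 Å molecular sieves, CH2Cl2, −20 °C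
Reagents that add atoms: tert-butyl hydroperoxide, CC(C)(C)OO
Why: Katsuki–Sharpless asymmetric epoxidation, in which D-(−)-diethyl tartrate directs oxygen to the face of the (E)-trisubstituted allylic alcohol that gives the (13R,14R)-epoxy alcohol (reagent control, as in geraniol to (2R,3R)-epoxygeraniol), the remote hydroxyl groups having no directing role.

Step 15
Reactants: 21 (13R,14R)-13,14-epoxylabdane-6α,8α,15-triol
Product: 22 (13R,14S)-13,14-epoxy-15-iodolabdane-6α,8α-diol
Conditions: PPh3, imidazole, I2, THF, 0 °C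
Reagents that add atoms: iodine, II
Why: Appel-type iodination converts only the primary alcohol into the iodide and should leave the hindered 6α-hydroxyl, the tertiary hydroxyl and the epoxide untouched.

Step 16
Reactants: 22 (13R,14S)-13,14-epoxy-15-iodolabdane-6α,8α-diol
Product: 23 (13R)-labd-14-ene-6α,8α,13-triol
Conditions: activated Zn dust, EtOH, reflux
Reagents that add atoms: none
Why: Reductive epoxide opening, in which zinc inserts into the C–I bond and the β-alkoxy organozinc eliminates to form the C14=C15 vinyl group, while the C13–O bond and with it the (13R) configuration are not touched.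

Step 17
Reactants: 23 (13R)-labd-14-ene-6α,8α,13-triol
Product: 24 (13R)-6α-[(Z)-2-methylbut-2-enoyloxy]labd-14-ene-8α,13-diol (target)
Conditions: angelic acid, 2,4,6-Cl3C6H2COCl, Et3N, toluene, 23 °C; filtrate, then 23, toluene, 80 °C
Reagents that add atoms: angelic acid, C/C=C(/C)C(=O)O
Why: Yamaguchi-type acylation with the preformed mixed anhydride acylates the only secondary hydroxyl (6α), the two tertiary hydroxyls being unreactive, and the base-free heating is chosen to avoid Z-to-E isomerisation to the tiglate.

Compound list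

1 | mesityl oxide (4-methylpent-3-en-2-one) | CC(=O)C=C(C)C | starting material
2 | 4,4-dimethylhept-6-en-2-one | CC(=O)CC(C)(C)CC=C | intermediate
3 | 2-hydroxy-6,6-dimethylnon-8-en-4-one (as lithium alkoxide, not isolated, carbinol centre unassigned) | CC(O)CC(=O)CC(C)(C)CC=C | intermediate
4 | 6,6-dimethyl-4-oxonon-8-en-2-yl methanesulfonate (not isolated) | CC(CC(=O)CC(C)(C)CC=C)OS(C)(=O)=O | intermediate
5 | (2E)-6,6-dimethylnona-2,8-dien-4-one | C/C=C/C(=O)CC(C)(C)CC=C | intermediate
6 | tert-butyl{[(2E,4Z)-6,6-dimethylnona-2,4,8-trien-4-yl]oxy}dimethylsilane | C/C=C/C(O[Si](C)(C)C(C)(C)C)=C/C(C)(C)CC=C | intermediate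
7 | methyl acetoacetate | COC(=O)CC(C)=O | starting material
8 | methyl (2E)-3-{[(trifluoromethyl)sulfonyl]oxy}but-2-enoate | COC(=O)/C=C(\C)OS(=O)(=O)C(F)(F)F | intermediate
9 | (2E)-4-hydroxybut-2-en-2-yl trifluoromethanesulfonate | OC/C=C(\C)OS(=O)(=O)C(F)(F)F | intermediate
10 | 9-[(5Z,7E)-6-[(tert-butyldimethylsilyl)oxy]-4,4-dimethylnona-5,7-dien-1-yl]-9-borabicyclo[3.3.1]nonane (not isolated) | C/C=C/C(O[Si](C)(C)C(C)(C)C)=C/C(C)(C)CCCB1C2CCCC1CCC2 | intermediate
11 | (2E,8Z,10E)-9-[(tert-butyldimethylsilyl)oxy]-3,7,7-trimethyldodeca-2,8,10-trien-1-ol | OC/C=C(\C)CCCC(C)(C)/C=C(O[Si](C)(C)C(C)(C)C)/C=C/C | intermediate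
12 | (2E,8Z,10E)-9-[(tert-butyldimethylsilyl)oxy]-3,7,7-trimethyldodeca-2,8,10-trienal | O=C/C=C(\C)CCCC(C)(C)/C=C(O[Si](C)(C)C(C)(C)C)/C=C/C | intermediate
13 | 6-[(tert-butyldimethylsilyl)oxy]-12,13,14,15,16-pentanorlabd-6-en-11-al (trans-fused, H-5α, H-8α, H-9α, C17 β, C20 β) | O=C[C@@H]1[C@@]2(C)CCCC(C)(C)[C@@H]2C(O[Si](C)(C)C(C)(C)C)=C[C@@H]1C | intermediate
14 | tert-butyldimethylsilyl enol ether of 13,14,15,16-tetranorlabda-6,11-dien-6-ol (H-5α, H-8α, H-9α) | C=C[C@@H]1[C@@]2(C)CCCC(C)(C)[C@@H]2C(O[Si](C)(C)C(C)(C)C)=C[C@@H]1C | intermediate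
15 | 13,14,15,16-tetranorlabda-7,11-dien-6-one (H-5α, H-9α) | C=C[C@@H]1[C@@]2(C)CCCC(C)(C)[C@@H]2C(=O)C=C1C | intermediate
16 | 7α,8α-epoxy-13,14,15,16-tetranorlabd-11-en-6-one (C17 β) | C=C[C@@H]1[C@@]2(C)CCCC(C)(C)[C@@H]2C(=O)[C@H]3O[C@]31C | intermediate
17 | 8α-hydroxy-13,14,15,16-tetranorlabd-11-en-6-one (not isolated) | C=C[C@@H]1[C@@]2(C)CCCC(C)(C)[C@@H]2C(=O)C[C@@]1(C)O | intermediate
18 | 13,14,15,16-tetranorlabd-11-ene-6α,8α-diol | C=C[C@@H]1[C@@]2(C)CCCC(C)(C)[C@@H]2[C@@H](O)C[C@@]1(C)O | intermediate
19 | 12-(9-borabicyclo[3.3.1]nonan-9-yl)-13,14,15,16-tetranorlabdane-6α,8α-diol (not isolated, hydroxyls may be transiently O-borylated) | B1(CC[C@@H]2[C@@]3(C)CCCC(C)(C)[C@@H]3[C@@H](O)C[C@@]2(C)O)C4CCCC1CCC4 | intermediate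
20 | (13E)-labd-13-ene-6α,8α,15-triol | OC/C=C(\C)CC[C@@H]1[C@@]2(C)CCCC(C)(C)[C@@H]2[C@@H](O)C[C@@]1(C)O | intermediate
21 | (13R,14R)-13,14-epoxylabdane-6α,8α,15-triol | OC[C@H]1O[C@]1(C)CC[C@@H]2[C@@]3(C)CCCC(C)(C)[C@@H]3[C@@H](O)C[C@@]2(C)O | intermediate
22 | (13R,14S)-13,14-epoxy-15-iodolabdane-6α,8α-diol | IC[C@H]1O[C@]1(C)CC[C@@H]2[C@@]3(C)CCCC(C)(C)[C@@H]3[C@@H](O)C[C@@]2(C)O | intermediate
23 | (13R)-labd-14-ene-6α,8α,13-triol | C=C[C@](C)(O)CC[C@@H]1[C@@]2(C)CCCC(C)(C)[C@@H]2[C@@H](O)C[C@@]1(C)O | intermediate
24 | (13R)-6α-[(Z)-2-methylbut-2-enoyloxy]labd-14-ene-8α,13-diol | C=C[C@](C)(O)CC[C@@H]1[C@@]2(C)CCCC(C)(C)[C@@H]2[C@@H](OC(=O)/C(C)=C\C)C[C@@]1(C)O | target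

Total step count: 17. Longest linear sequence: 15 steps (steps 1–3 and 6–17; steps 4 and 5 make the C4 coupling partner 9 used in steps 6 and 13).

Steps most likely to fail

Step 8 (key cycloaddition). Bond formation at the fully substituted C10 may be too slow, closure may leak through the exo (cis-fusing) transition state, and the facial control by the catalyst may be weak or reversed. The fallback uses a covalently bound controller; it sets out from 6 and comes back at 13. (S)-4-Benzyloxazolidin-2-one is N-acetoacetylated with 2,2,6-trimethyl-4H-1,3-dioxin-4-one (toluene, 110 °C) to (S)-4-benzyl-3-(3-oxobutanoyl)oxazolidin-2-one F1, which is O-triflated (Tf2O, iPr2NEt, CH2Cl2, −78 °C) to its (E)-enol triflate F2. Borane 10, made from 6 as in step 6, is coupled with F2 under the Suzuki–Miyaura conditions of step 6 to the trienimide F3. Me2AlCl (1.4 equiv), CH2Cl2, −30 °C should give the cycloadduct imide F4 by an auxiliary-controlled intramolecular Diels–Alder reaction through the chelated s-cis N-enoyl complex, in which the benzyl group covers the Si face of C10. LiBH4 in THF/MeOH removes the auxiliary to give the primary alcohol F5, and Dess–Martin oxidation (NaHCO3, CH2Cl2) returns the route to aldehyde 13.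

Step 11 (nucleophilic epoxidation). Addition of hydroperoxide to the hindered β,β-disubstituted enone may be sluggish or occur from the β-face, and the base may cause deconjugation or epimerisation through the acidic C9–H, which is γ to the enone and allylic to the vinyl group. The fallback sets out from 15 and comes back at 17. Copper-catalysed conjugate borylation (CuCl, NaOtBu, bis[2-(diphenylphosphino)phenyl] ether, B2pin2, MeOH, THF, 23 °C) should deliver boron to C8 from the α-face to give the β-boryl ketone F6. Oxidation with NaBO3·4H2O (THF/H2O) proceeds with retention and gives the β-hydroxy ketone 17, now isolated, which the second stage of step 12 (Li, NH3, EtOH) reduces to 18.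

Step 17 (angeloylation). Acylation of the 6α-hydroxyl, which is flanked by the C4 gem-dimethyl group, may be slow, and the angeloyl unit may isomerise from Z to E (tiglate) on prolonged heating. The fallback sets out from 23 and comes back at 24. The 6α-hydroxyl is acylated with 2-[bis(2,2,2-trifluoroethoxy)phosphoryl]propanoic acid (N,N′-dicyclohexylcarbodiimide, 4-(dimethylamino)pyridine, CH2Cl2) to the phosphonate ester F7. A Z-selective Still–Gennari olefination with acetaldehyde (KN(SiMe3)2, 18-crown-6, THF, −78 °C) then builds the (Z)-2-methylbut-2-enoate on the molecule and gives 24.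

Further compounds

F1 | step 8 | (S)-4-benzyl-3-(3-oxobutanoyl)oxazolidin-2-one | CC(=O)CC(=O)N1[C@@H](Cc2ccccc2)COC1=O
F2 | step 8 | (2E)-4-[(4S)-4-benzyl-2-oxooxazolidin-3-yl]-4-oxobut-2-en-2-yl trifluoromethanesulfonate | C/C(OS(=O)(=O)C(F)(F)F)=C\C(=O)N1[C@@H](Cc2ccccc2)COC1=O
F3 | step 8 | (4S)-4-benzyl-3-[(2E,8Z,10E)-9-[(tert-butyldimethylsilyl)oxy]-3,7,7-trimethyldodeca-2,8,10-trienoyl]oxazolidin-2-one | C/C=C/C(O[Si](C)(C)C(C)(C)C)=C/C(C)(C)CCC/C(C)=C/C(=O)N1[C@@H](Cc2ccccc2)COC1=O
F4 | step 8 | N-acyl oxazolidinone of the cycloadduct (acid oxidation level of 13 at C11, same ring stereochemistry) | O=C([C@@H]1[C@@]2(C)CCCC(C)(C)[C@@H]2C(O[Si](C)(C)C(C)(C)C)=C[C@@H]1C)N1[C@@H](Cc2ccccc2)COC1=O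
F5 | step 8 | 6-[(tert-butyldimethylsilyl)oxy]-12,13,14,15,16-pentanorlabd-6-en-11-ol | OC[C@@H]1[C@@]2(C)CCCC(C)(C)[C@@H]2C(O[Si](C)(C)C(C)(C)C)=C[C@@H]1C
F6 | step 11 | 8α-(4,4,5,5-tetramethyl-1,3,2-dioxaborolan-2-yl)-13,14,15,16-tetranorlabd-11-en-6-one | C=C[C@@H]1[C@@]2(C)CCCC(C)(C)[C@@H]2C(=O)C[C@@]1(C)B1OC(C)(C)C(C)(C)O1
F7 | step 17 | (13R)-8α,13-dihydroxylabd-14-en-6α-yl 2-[bis(2,2,2-trifluoroethoxy)phosphoryl]propanoate (mixture at the phosphonate α-carbon) | C=C[C@](C)(O)CC[C@@H]1[C@@]2(C)CCCC(C)(C)[C@@H]2[C@@H](OC(=O)C(C)P(=O)(OCC(F)(F)F)OCC(F)(F)F)C[C@@]1(C)O
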